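## Structural features

The target is a tetrabrominated 2,2′-dihydroxydiphenyl ether: two benzene rings joined only through one oxygen atom, each carrying a hydroxyl group ortho to that oxygen. Ring A is numbered C1 (OH), C2 (bridging oxygen) and C4 (Br), with C3, C5 and C6 unsubstituted, and ring B is numbered C1′ (bridging oxygen), C2′ (OH), C3′ (Br), C4′ (H), C5′ (Br) and C6′ (Br). There is no stereocentre and no hindered axis, so the whole problem is one of regiochemistry. The four aryl C–Br bonds rule out reductive conditions, halogen–metal exchange and zerovalent palladium late in the route, and the electron-rich bromophenols are prone to oxidation and over-halogenation. The real difficulty is threefold: the two rings are electronically alike, yet ring B must take bromine ortho and para to its hydroxyl (C3′, C5′) while the equally activated C6 of ring A stays free; the C6′ bromine is meta to the ring B hydroxyl and cannot be placed by phenol-directed substitution; and the ether oxygen sits on a ring B carbon flanked by two substituents, which makes a late aryl C–O coupling unattractive. The key step exploits the fact that C6–C1(OH)–C2(O) of ring A maps onto a ketone with two α-carbons, one already bonded to the ether oxygen, and C3–C4(Br)–C5 onto a symmetric 2-bromo-1,3-dialdehyde. Ring A can therefore be grown onto the existing aryloxy group with its bromine fixed para to the hydroxyl.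

## Logic of the disconnections

12 ⇒ 11. The O–S bond of a sulfonate on the ring A oxygen is restored. The ring A hydroxyl has to be an electron-poor substituent while ring B is halogenated, and a sulfonate neither migrates nor activates. The gain is an electronic difference between two otherwise similar rings. The forward cleavage must break S–O without displacing aryl bromide and without moving ring A between the two oxygens of ring B.

11 ⇒ 10. The C3′–Br and C5′–Br bonds are cut. Both positions are ortho or para to the free C2′ hydroxyl of 10, so phenol-directed substitution can put them in. This removes two of the four halogens and leaves only C4–Br and C6′–Br, which come from starting materials. The forward step must stop after two bromines and stay on ring B, away from C4′ and from C5 of ring A.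

10 ⇒ 8 (through 9). The O–CH3 bond on the C2′ oxygen is restored. That hydroxyl needs a base-stable mask during ring construction, and the methyl ether traces ring B back to a catalogue phenol. The forward cleavage must distinguish the alkyl–oxygen bond from the diaryl ether and the sulfonate.

8 ⇒ 7. The O–S bond is cut. The sulfonate is introduced when 7 has only one free hydroxyl, so no selectivity question arises. The demand on the forward step is negligible.

7 ⇒ 3 + 4 (through 5 and 6). The C2–C3 and C5–C6 bonds of ring A are cut. This builds ring A around the ether oxygen already present, avoids a hindered diaryl ether coupling, and fixes C4–Br para to the hydroxyl through the symmetry of 4. The gain is the largest of the route: one ring, two skeletal bonds, and two three-carbon pieces of low complexity. The forward step must form both C–C bonds faster than 4 is degraded, which is why 4 is converted in the flask into 5, and 6 must adopt the geometry that allows closure.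

3 ⇒ 1 + 2. The O–CH2 bond is cut. The ether oxygen is attached by substitution at sp3 carbon, and both fragments are purchased. O-alkylation of the hindered phenoxide must outrun base-induced self-condensation of 2.

## Other disconnections considered

Alternative 1: The cut falls on the two aryl C–OH bonds, C1–O of ring A and C2′–O of ring B, of a diaryl ether that is bought intact.
- Forward sequence: 2-phenoxyaniline A1 would be masked by Paal–Knorr condensation as the 2,5-dimethylpyrrole A2. As the key step, A2 would be lithiated on both rings next to the ether oxygen (n-BuLi, TMEDA), borylated with B(OMe)3 and oxidised (H2O2, NaOH) to bis-phenol A3 in one flask. Unmasking would give aminobisphenol A4, whose amino and hydroxyl groups both direct to C3′ and C5′, so three equivalents of an electrophilic bromine source should give A5. A Sandmeyer reaction (NaNO2, HBr, CuBr) would then turn the amino group into the C6′ bromine of 12.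
- In its favour: the ether bond never has to be made. The nitrogen is the handle for C6′–Br, makes ring B the more reactive ring, and leaves no trace. The sequence is about five steps against six, so on step economy and on protecting-group economy at the ring A hydroxyl this alternative is the better one.
- Against it here: the double metalation must pick two specific ortho positions in competition with the position next to the pyrrole nitrogen and with lateral metalation of the pyrrole methyl groups, and a second lithiation of an already metalated diaryl ether is slow. Ring A must then accept exactly one bromine para to a free hydroxyl while C6 stays open, which is the over-halogenation problem the chosen plan removes with a sulfonate. The diazotisation is asked of an electron-rich, oxidisable aminophenol.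
- Comparison: on structure the two plans are equal in avoiding a hindered C–O coupling. On mechanism the chosen plan sets C4–Br and C6′–Br by construction, whereas this one relies on kinetic site selectivity in three separate operations. That is why it was not preferred although it is shorter.

Alternative 2: The cut falls on the bridging O–C1′ bond and the C6′–Br bond, made together on an aryne.
- Forward sequence: the aryne released from iodoaryl triflate A6 with iPrMgCl·LiCl, which carries boron next to the strained bond, would take up the chloromagnesium salt (ArOMgCl) of 5-bromo-2-methoxyphenol A7 at the aryne carbon next to boron. The aryl–magnesium bond (ArMgCl) left at the neighbouring carbon would be quenched with an electrophilic bromine source to give boronate A8. Oxidation of the C–B bond would give phenol A9, dibromination ortho and para to the new hydroxyl would give A10, and demethylation would give 12.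
- In its favour: the three contiguous substituents of ring B are placed in one operation with regiochemistry dictated by boron. Ring A keeps its hydroxyl as a catalogue methyl ether until the last step, so no protection–deprotection pair is needed; on this point it is better than the chosen plan. The bromination then distinguishes a free phenol from an anisole ring, a bias at least as good as phenol against aryl sulfonate.
- Against it here: A6 has to be made in several steps. A phenoxide is a modest aryne nucleophile and must outrun addition of the Grignard reagent itself. The aryl bromide of A7 is exposed to a halogen–magnesium exchange reagent. Three-component aryne couplings with oxygen nucleophiles followed by halogen quench are far less established than those with nitrogen or carbon nucleophiles.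
- Comparison: on structure the plans are equal in fixing the C6′ bromine unambiguously. On mechanism the chosen plan uses polar condensation chemistry that tolerates aryl bromides, where this one needs organomagnesium intermediates beside them. On step count the alternative is longer once the synthesis of A6 is counted (about seven to eight steps against six).

Alternative 3: The cut falls on a ring B C–C bond, between the ether-bearing carbon C1′ and one of its neighbours, with ring B carried at the oxidation level of a cyclohexane-1,3-dione.
- Forward sequence: keto ester A11, from alkylation of A7 with an α-halo keto ester, would be cyclised with base (NaOMe or KOtBu). The enolate at the aryloxymethyl carbon attacks the ester carbonyl in a Claisen (Dieckmann-type) condensation and gives dione A12. One carbonyl would then be converted into the vinyl bromide of bromoenone A13. The ring would be aromatised by α,α-dibromination at the remaining α-methylene, loss of one HBr and tautomerisation to phenol A14. The position para to the new hydroxyl would be brominated to A10, and ring A demethylated to 12.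
- In its favour: the cyclisation is a textbook ring closure driven by formation of the stabilised dione enolate, and in reliability it is better than the key step chosen here. The two carbonyl carbons programme C2′–OH and C6′–Br, the position that phenol-directed substitution cannot reach. The ether bond is again made by alkylation at sp3 carbon (equal to the chosen plan), and ring A stays a methyl ether throughout, so no sulfonate is needed.
- Against it here: the arene is reached only after three further halogenation and elimination operations, in which the anisole ring A and the enolisable ketone compete for bromine and aromatisation can stop short or overshoot. The α-halo keto ester is not a catalogue compound. The total is about eight steps against six.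
- Comparison: the chosen plan forms an aromatic ring at the correct oxidation level in one operation and carries both awkward bromines in from starting materials, at the price of a less proven condensation.

Key step: step 2

Remark on the chemistry: 4 is drawn as the dialdehyde although it reacts as its enol. Intermediate 6 is drawn for first C–C bond formation at the aryloxy-bearing α-carbon; the opposite order leads to the same ring. The double-bond geometries shown for 5 and 6 are those expected to react and are assumed to interconvert readily.

## Route

Step 1
Reactants: 1 2-bromo-6-methoxyphenol; 2 chloroacetone (1-chloropropan-2-one)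
Product: 3 1-(2-bromo-6-methoxyphenoxy)propan-2-one
Conditions: K2CO3, KI (cat.), acetone, reflux
Reagents that add atoms: none
Why: Williamson ether synthesis: the phenoxide formed with K2CO3 displaces chloride from the activated α-chloro ketone by SN2 (iodide catalysis through Finkelstein exchange); O-alkylation of 2,6-disubstituted phenoxides with α-halo ketones is routine, and the aryl bromide and methyl ether are inert.

Step 2
Reactants: 3 1-(2-bromo-6-methoxyphenoxy)propan-2-one; 4 2-bromomalonaldehyde
Product: 7 4-bromo-2-(2-bromo-6-methoxyphenoxy)phenol, via 2-bromovinamidinium chloride 5 (not isolated), via open-chain aminodienone 6 (not isolated)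
Conditions: 4, Me2NH (2 M in THF), Me2NH·HCl, EtOH, 60 °C, then toluene azeotrope; 3, KOtBu, THF, 0 °C to 50 °C; aq. HCl
Reagents that add atoms: none
Why: Condensation of 4 with Me2NH and Me2NH·HCl converts the base-labile α-bromo dialdehyde into vinamidinium salt 5, in which bromine is vinylic and both termini are equivalent iminium-type electrophiles. KOtBu then gives the enolate of 3, preferentially at the more acidic aryloxy-bearing α-carbon, which adds to one terminus of 5 and expels Me2NH (addition–elimination) to form C2–C3 in aminodienone 6; first attack through the methyl carbon would lead to the same ring. A second deprotonation at the remaining α-carbon gives a trienolate that closes ring A by forming C5–C6, a 6π-electrocyclisation that is formally 6-(enolendo)-endo-trig at the C4=C5 bond of the neutral enamine and 6-(enolendo)-exo-trig at C=N+ in its iminium resonance form, both allowed closures; loss of the second Me2NH and tautomerisation of the cyclohexadienone then give the phenoxide of 7. The closest known reaction type is the benzannulation of ketones having two enolisable α-carbons with 2-substituted malonaldehydes or their vinamidinium salts, long used with nitromalonaldehyde to make 4-nitrophenols. No stereocentre is formed, and regiochemistry is not in question because the three-carbon electrophile is symmetric: its central C–Br carbon must end para to the new hydroxyl and the aryloxy group ortho to it. The selectivity needed is chemoselectivity, C–C bond formation at both α-carbons ahead of bromide loss, self-condensation of 3 or enamine formation (which would lead to an N,N-dimethylaniline instead of the phenol); the vinamidinium form of the electrophile and an alkoxide base in aprotic solvent are meant to secure it. Ring closure needs the acetyl group and the bromovinyl arm cis on the C2=C3 double bond of 6, a geometry the push–pull dienamine should reach by easy isomerisation on warming.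

Step 3
Reactants: 7 4-bromo-2-(2-bromo-6-methoxyphenoxy)phenol
Product: 8 4-bromo-2-(2-bromo-6-methoxyphenoxy)phenyl methanesulfonate
Conditions: MsCl, Et3N, CH2Cl2, 0 °C
Reagents that add atoms: methanesulfonyl chloride, CS(=O)(=O)Cl
Why: O-Sulfonylation of the only free hydroxyl (mesylation); the mesylate withdraws electron density from ring A, does not migrate under the acidic conditions that follow, and is stable to BBr3 and Br2.

Step 4
Reactants: 8 4-bromo-2-(2-bromo-6-methoxyphenoxy)phenyl methanesulfonate
Product: 10 4-bromo-2-(2-bromo-6-hydroxyphenoxy)phenyl methanesulfonate, via aryloxydibromoborane 9 (not isolated)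
Conditions: BBr3, CH2Cl2, −78 °C to 0 °C; H2O work-up
Reagents that add atoms: none
Why: Lewis acid-mediated cleavage of an aryl methyl ether: boron binds the methoxy oxygen and bromide attacks the methyl carbon by SN2 to give borate 9 and MeBr, and water then hydrolyses 9; the diaryl ether offers no sp3 carbon for attack, and the aryl sulfonate and aryl bromides do not react.

Step 5
Reactants: 10 4-bromo-2-(2-bromo-6-hydroxyphenoxy)phenyl methanesulfonate
Product: 11 4-bromo-2-(2,3,5-tribromo-6-hydroxyphenoxy)phenyl methanesulfonate
Conditions: Br2 (2.05 equiv), AcOH, rt
Reagents that add atoms: bromine, BrBr
Why: Electrophilic aromatic substitution directed by the free hydroxyl of ring B to its ortho and para positions (C3′ and C5′); C4′ is meta to that hydroxyl and ring A is deactivated by the mesylate and its bromine, so two equivalents of Br2 should be consumed on ring B only.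

Step 6
Reactants: 11 4-bromo-2-(2,3,5-tribromo-6-hydroxyphenoxy)phenyl methanesulfonate
Product: 12 3,4,6-tribromo-2-(5-bromo-2-hydroxyphenoxy)phenol (target)
Conditions: NaOH, MeOH–H2O, 60 °C; then aq. HCl
Reagents that add atoms: none
Why: Alkaline cleavage of the aryl methanesulfonate (hydroxide attack at sulfur or E1cB sulfene formation) releases the ring A phenoxide; ring B is present as its phenoxide and is thereby shielded from nucleophilic displacement of bromide, and acidification returns the bis-phenol.

## Compound list

1 | 2-bromo-6-methoxyphenol | COc1cccc(Br)c1O | starting material
2 | chloroacetone (1-chloropropan-2-one) | CC(=O)CCl | starting material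
3 | 1-(2-bromo-6-methoxyphenoxy)propan-2-one | CC(=O)COc1c(Br)cccc1OC | intermediate
4 | 2-bromomalonaldehyde | O=CC(Br)C=O | starting material
5 | 2-bromo-1,3-bis(dimethylamino)trimethinium chloride, N-[(2Z)-2-bromo-3-(dimethylamino)prop-2-en-1-ylidene]-N-methylmethanaminium chloride | CN(C)/C=C(Br)/C=[N+](C)C.[Cl-] | intermediate
6 | (3E,5Z)-5-bromo-3-(2-bromo-6-methoxyphenoxy)-6-(dimethylamino)hexa-3,5-dien-2-one | CC(=O)/C(Oc1c(Br)cccc1OC)=C\C(Br)=C\N(C)C | intermediate
7 | 4-bromo-2-(2-bromo-6-methoxyphenoxy)phenol | Oc1ccc(Br)cc1Oc1c(Br)cccc1OC | intermediate
8 | 4-bromo-2-(2-bromo-6-methoxyphenoxy)phenyl methanesulfonate | CS(=O)(=O)Oc1ccc(Br)cc1Oc1c(Br)cccc1OC | intermediate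
9 | 4-bromo-2-{2-bromo-6-[(dibromoboranyl)oxy]phenoxy}phenyl methanesulfonate | CS(=O)(=O)Oc1ccc(Br)cc1Oc1c(Br)cccc1OB(Br)Br | intermediate
10 | 4-bromo-2-(2-bromo-6-hydroxyphenoxy)phenyl methanesulfonate | CS(=O)(=O)Oc1ccc(Br)cc1Oc1c(Br)cccc1O | intermediate
11 | 4-bromo-2-(2,3,5-tribromo-6-hydroxyphenoxy)phenyl methanesulfonate | CS(=O)(=O)Oc1ccc(Br)cc1Oc1c(O)c(Br)cc(Br)c1Br | intermediate
12 | 3,4,6-tribromo-2-(5-bromo-2-hydroxyphenoxy)phenol | Oc1ccc(Br)cc1Oc1c(O)c(Br)cc(Br)c1Br | target

## Step count and risks

Total step count: 6. Longest linear sequence: 6 steps (1 → 3 → 7 → 8 → 10 → 11 → 12); 2 and 4 enter as purchased reagents.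

Least certain steps:

Step 2 (key step). The cascade may stall after the first C–C bond or divert to intermolecular condensation, because the second deprotonation must occur at the less acidic methyl carbon and closure needs the cis arrangement on C2=C3. Loss of bromide from the three-carbon unit or self-condensation of 3 under KOtBu would add to the loss. The fallback uses known chemistry, leaves the condensation approach, sets out from 1 and comes back at 7. Nucleophilic aromatic substitution of 1 on 4-bromo-2-fluorobenzaldehyde (K2CO3, DMF, 100 °C) should give 4-bromo-2-(2-bromo-6-methoxyphenoxy)benzaldehyde F1, the fluorine ortho to the formyl group being displaced far faster than the para bromine. Baeyer–Villiger oxidation (mCPBA, CH2Cl2) should give 4-bromo-2-(2-bromo-6-methoxyphenoxy)phenyl formate F2 by migration of the electron-rich aryl group, and hydrolysis (NaOH, MeOH–H2O, room temperature, then acid) should give 7.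

Step 5. Stoichiometric control may be lost: the second bromination of ring B slows after the first, so mixtures of under- and over-brominated material, including attack on ring A para to the ether oxygen, may arise. The fallback replaces the single double substitution by a staged halogenation resting on two different selectivity principles; it sets out from 10 and comes back at 11. Para-selective monobromination with Bu4NBr3 (CH2Cl2–MeOH) should give 4-bromo-2-(2,3-dibromo-6-hydroxyphenoxy)phenyl methanesulfonate F3, which is isolated and then brominated ortho to the hydroxyl with NBS and catalytic iPr2NH (CH2Cl2) to give 11.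

Step 6. S–O cleavage of the mesylate may be sluggish in a substrate that is already an anion. The forcing conditions then needed invite displacement of bromide on the sulfonate-bearing ring or Smiles-type migration of ring A between the two oxygen atoms of ring B. The fallback uses a sulfonate that leaves at room temperature; it sets out from 7 and comes back at 12. Tf2O and pyridine (CH2Cl2, 0 °C) should give 4-bromo-2-(2-bromo-6-methoxyphenoxy)phenyl trifluoromethanesulfonate F4. BBr3 (CH2Cl2) should give 4-bromo-2-{2-bromo-6-[(dibromoboranyl)oxy]phenoxy}phenyl trifluoromethanesulfonate F5, hydrolysed on work-up to 4-bromo-2-(2-bromo-6-hydroxyphenoxy)phenyl trifluoromethanesulfonate F6. Br2 in AcOH should give 4-bromo-2-(2,3,5-tribromo-6-hydroxyphenoxy)phenyl trifluoromethanesulfonate F7, and Et4NOH in aqueous dioxane at room temperature, followed by acidification, should release 12.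

## Further compounds

F1 | step 2 | 4-bromo-2-(2-bromo-6-methoxyphenoxy)benzaldehyde | O=Cc1ccc(Br)cc1Oc1c(Br)cccc1OC
F2 | step 2 | 4-bromo-2-(2-bromo-6-methoxyphenoxy)phenyl formate | O=COc1ccc(Br)cc1Oc1c(Br)cccc1OC
F3 | step 5 | 4-bromo-2-(2,3-dibromo-6-hydroxyphenoxy)phenyl methanesulfonate | CS(=O)(=O)Oc1ccc(Br)cc1Oc1c(O)ccc(Br)c1Br
F4 | step 6 | 4-bromo-2-(2-bromo-6-methoxyphenoxy)phenyl trifluoromethanesulfonate | O=S(=O)(Oc1ccc(Br)cc1Oc1c(Br)cccc1OC)C(F)(F)F
F5 | step 6 | 4-bromo-2-{2-bromo-6-[(dibromoboranyl)oxy]phenoxy}phenyl trifluoromethanesulfonate | O=S(=O)(Oc1ccc(Br)cc1Oc1c(Br)cccc1OB(Br)Br)C(F)(F)F
F6 | step 6 | 4-bromo-2-(2-bromo-6-hydroxyphenoxy)phenyl trifluoromethanesulfonate | O=S(=O)(Oc1ccc(Br)cc1Oc1c(Br)cccc1O)C(F)(F)F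
F7 | step 6 | 4-bromo-2-(2,3,5-tribromo-6-hydroxyphenoxy)phenyl trifluoromethanesulfonate | O=S(=O)(Oc1ccc(Br)cc1Oc1c(O)c(Br)cc(Br)c1Br)C(F)(F)F
A1 | alternative 1 | 2-phenoxyaniline | Nc1ccccc1Oc1ccccc1
A2 | alternative 1 | 2,5-dimethyl-1-(2-phenoxyphenyl)-1H-pyrrole | Cc1ccc(C)n1-c1ccccc1Oc1ccccc1
A3 | alternative 1 | 3-(2,5-dimethylpyrrol-1-yl)-2-(2-hydroxyphenoxy)phenol | Cc1ccc(C)n1-c1cccc(O)c1Oc1ccccc1O
A4 | alternative 1 | 3-amino-2-(2-hydroxyphenoxy)phenol | Nc1cccc(O)c1Oc1ccccc1O
A5 | alternative 1 | 3-amino-4,6-dibromo-2-(5-bromo-2-hydroxyphenoxy)phenol | Nc1c(Br)cc(Br)c(O)c1Oc1cc(Br)ccc1O
A6 | alternative 2 | 2-iodo-6-(4,4,5,5-tetramethyl-1,3,2-dioxaborolan-2-yl)phenyl trifluoromethanesulfonate | CC1(C)OB(OC1(C)C)c1cccc(I)c1OS(=O)(=O)C(F)(F)F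
A7 | alternative 2 | 5-bromo-2-methoxyphenol | COc1ccc(Br)cc1O
A8 | alternative 2 | 2-[3-bromo-2-(5-bromo-2-methoxyphenoxy)phenyl]-4,4,5,5-tetramethyl-1,3,2-dioxaborolane | CC1(C)OB(OC1(C)C)c1cccc(Br)c1Oc1cc(Br)ccc1OC
A9 | alternative 2 | 3-bromo-2-(5-bromo-2-methoxyphenoxy)phenol | Oc1cccc(Br)c1Oc1cc(Br)ccc1OC
A10 | alternative 2 | 3,4,6-tribromo-2-(5-bromo-2-methoxyphenoxy)phenol | Oc1c(Br)cc(Br)c(Br)c1Oc1cc(Br)ccc1OC
A11 | alternative 3 | methyl 6-(5-bromo-2-methoxyphenoxy)-5-oxohexanoate | COC(=O)CCCC(=O)COc1cc(Br)ccc1OC
A12 | alternative 3 | 2-(5-bromo-2-methoxyphenoxy)cyclohexane-1,3-dione | O=C1CCCC(=O)C1Oc1cc(Br)ccc1OC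
A13 | alternative 3 | 3-bromo-2-(5-bromo-2-methoxyphenoxy)cyclohex-2-en-1-one | O=C1CCCC(Br)=C1Oc1cc(Br)ccc1OC
A14 | alternative 3 | 3,6-dibromo-2-(5-bromo-2-methoxyphenoxy)phenol | Oc1c(Br)ccc(Br)c1Oc1cc(Br)ccc1OC
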